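## Retrosynthetic overview

1. The ring B–ring C biaryl bond is cut last (Suzuki–Miyaura), giving two O-benzyl-protected olivil units: unit 1 (rings A/B) as an aryl boronate on ring B and unit 2 (rings C/D) as an aryl bromide on ring C. Global O-debenzylation is the final step.
2. Each oxolane (O1, C2, C3, C4, C5) is cut at C2–C3 and C4–C5 into a carbonyl ylide (benzylic C2–O1–C5H2) and a C3=C4 acceptor alkene: a (3+2) cycloaddition.
3. The enabling feature is that O1 sits between a benzylic C2 carrying a 4-oxygenated aryl ring (stabilises positive charge, polarising the dipole) and an unsubstituted C5H2, while C3 and C4 carry the substituents of a β-functionalised acrylate. The C3 CH2OH is carried as an acyl group on a chiral sultam, and the C4 tertiary OH as a pinacolboryl group trans to that acyl group.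
4. Dipolarophiles come from benzylic bromide + N-propioloyl sultam (copper coupling), then syn borylcupration. Ylide precursors are bis[(trimethylsilyl)methyl] acetals of the two benzaldehydes.
5. Ring order: oxolane of unit 2 (key step) and oxolane of unit 1 (same reaction, in parallel), then the biaryl bond; no further ring is formed.

Key step: step 12

Remark on numbering: in both units the oxolane is O1, C2 (aryl), C3 (CH2OH), C4 (carbinol, benzyl), C5 (CH2). Ring A is the benzyl ring of unit 1, ring B the C2-aryl ring of unit 1, ring C the benzyl ring of unit 2, ring D the C2-aryl ring of unit 2.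

Assumption: thermal additions to N-enoyl bornane-10,2-sultams are taken to occur on the C-alpha Re face of the (2R)-auxiliary (s-cis enoyl, C=O anti to SO2, a sulfonyl oxygen over the Si face). This sense is derived from a conformational model, not from a demonstrated carbonyl ylide case; if it proved opposite, the (2S)-sultam would be used with no other change.

## Route

Step 1
Reactants: 1 5-bromovanillin (3-bromo-4-hydroxy-5-methoxybenzaldehyde)
Product: 2 4-(benzyloxy)-3-bromo-5-methoxybenzaldehyde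
Conditions: BnBr, K2CO3, DMF, 60 °C
Reagents that add atoms: benzyl bromide BrCc1ccccc1
Why: Williamson etherification of the phenoxide; the benzyl ether tolerates fluoride, hydride, alkaline peroxide and palladium coupling and is removed by hydrogenolysis at the end.

Step 2
Reactants: 2 4-(benzyloxy)-3-bromo-5-methoxybenzaldehyde
Product: 3 [4-(benzyloxy)-3-bromo-5-methoxyphenyl]methanol
Conditions: NaBH4, MeOH/THF, 0 °C
Reagents that add atoms: none
Why: Borohydride reduction of the aldehyde, which leaves the aryl bromide and benzyl ether untouched.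

Step 3
Reactants: 3 [4-(benzyloxy)-3-bromo-5-methoxyphenyl]methanol
Product: 4 2-(benzyloxy)-1-bromo-5-(bromomethyl)-3-methoxybenzene
Conditions: PBr3, CH2Cl2, 0 °C
Reagents that add atoms: phosphorus tribromide BrP(Br)Br
Why: Bromination of a benzylic alcohol through its phosphite ester (SN2); the bromide is used without storage.

Step 4
Reactants: 5 [4-(benzyloxy)-3-methoxyphenyl]methanol
Product: 6 1-(benzyloxy)-4-(bromomethyl)-2-methoxybenzene
Conditions: PBr3, CH2Cl2, 0 °C
Reagents that add atoms: phosphorus tribromide BrP(Br)Br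
Why: The same benzylic bromination through the phosphite ester as in step 3.

Step 5
Reactants: 7 (2R)-bornane-10,2-sultam; 8 propiolic acid
Product: 10 N-propioloyl-(2R)-bornane-10,2-sultam, via propiolic pivalic anhydride 9 (not isolated)
Conditions: 8, t-BuCOCl, Et3N, THF, −20 °C; then lithiated 7 (n-BuLi, THF, −78 °C), −78 to 0 °C
Reagents that add atoms: none
Why: N-acylation of the sultam anion by a mixed pivalic anhydride, which should be attacked at the unhindered and more electrophilic propioloyl carbonyl.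

Step 6
Reactants: 4 2-(benzyloxy)-1-bromo-5-(bromomethyl)-3-methoxybenzene; 10 N-propioloyl-(2R)-bornane-10,2-sultam
Product: 11 N-{4-[4-(benzyloxy)-3-bromo-5-methoxyphenyl]but-2-ynoyl}-(2R)-bornane-10,2-sultam
Conditions: CuI (10 mol%), K2CO3, n-Bu4NI, MeCN, rt
Reagents that add atoms: none
Why: Copper-catalysed C(sp)–C(sp3) coupling of the copper acetylide of an electron-poor terminal alkyne with a benzylic bromide; the aryl bromide does not react under these conditions.

Step 7
Reactants: 6 1-(benzyloxy)-4-(bromomethyl)-2-methoxybenzene; 10 N-propioloyl-(2R)-bornane-10,2-sultam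
Product: 12 N-{4-[4-(benzyloxy)-3-methoxyphenyl]but-2-ynoyl}-(2R)-bornane-10,2-sultam
Conditions: CuI (10 mol%), K2CO3, n-Bu4NI, MeCN, rt
Reagents that add atoms: none
Why: The same copper-catalysed acetylide–benzyl bromide coupling as in step 6.

Step 8
Reactants: 11 N-{4-[4-(benzyloxy)-3-bromo-5-methoxyphenyl]but-2-ynoyl}-(2R)-bornane-10,2-sultam
Product: 13 N-{(Z)-4-[4-(benzyloxy)-3-bromo-5-methoxyphenyl]-3-(4,4,5,5-tetramethyl-1,3,2-dioxaborolan-2-yl)but-2-enoyl}-(2R)-bornane-10,2-sultam (boron trans to the acyl group)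
Conditions: B2pin2, CuCl (5 mol%), Xantphos (5 mol%), NaOt-Bu (10 mol%), MeOH (2 equiv), THF, 0 °C to rt
Reagents that add atoms: bis(pinacolato)diboron CC1(C)OB(OC1(C)C)B1OC(C)(C)C(C)(C)O1
Why: Copper-catalysed formal hydroboration of an alkynoyl unit (borylcupration, then protonation by MeOH), in which syn addition with boron at the β-carbon should give the (Z)-alkene with boron trans to the acyl group, the geometry that later becomes the trans C4–O/C3–CH2OH relation.

Step 9
Reactants: 12 N-{4-[4-(benzyloxy)-3-methoxyphenyl]but-2-ynoyl}-(2R)-bornane-10,2-sultam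
Product: 14 N-{(Z)-4-[4-(benzyloxy)-3-methoxyphenyl]-3-(4,4,5,5-tetramethyl-1,3,2-dioxaborolan-2-yl)but-2-enoyl}-(2R)-bornane-10,2-sultam (boron trans to the acyl group)
Conditions: B2pin2, CuCl (5 mol%), Xantphos (5 mol%), NaOt-Bu (10 mol%), MeOH (2 equiv), THF, 0 °C to rt
Reagents that add atoms: bis(pinacolato)diboron CC1(C)OB(OC1(C)C)B1OC(C)(C)C(C)(C)O1
Why: The same copper-catalysed syn borylcupration–protonation as in step 8, giving the (Z)-alkene.

Step 10
Reactants: 15 4-(benzyloxy)-3-methoxybenzaldehyde; 16 (trimethylsilyl)methanol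
Product: 17 1-(benzyloxy)-4-{bis[(trimethylsilyl)methoxy]methyl}-2-methoxybenzene
Conditions: 16 (3 equiv), PPTS (cat.), toluene, reflux, Dean–Stark; Et3N quench
Reagents that add atoms: none
Why: Acid-catalysed acetalisation driven by azeotropic removal of water; the acetal carries the future C2, O1 and C5 of ring-D unit 2 and is handled on base-washed media.

Step 11
Reactants: 2 4-(benzyloxy)-3-bromo-5-methoxybenzaldehyde; 16 (trimethylsilyl)methanol
Product: 18 2-(benzyloxy)-5-{bis[(trimethylsilyl)methoxy]methyl}-1-bromo-3-methoxybenzene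
Conditions: 16 (3 equiv), PPTS (cat.), toluene, reflux, Dean–Stark; Et3N quench
Reagents that add atoms: none
Why: The same acid-catalysed acetalisation with azeotropic water removal as in step 10.

Step 12
Reactants: 17 1-(benzyloxy)-4-{bis[(trimethylsilyl)methoxy]methyl}-2-methoxybenzene; 13 N-{(Z)-4-[4-(benzyloxy)-3-bromo-5-methoxyphenyl]-3-(4,4,5,5-tetramethyl-1,3,2-dioxaborolan-2-yl)but-2-enoyl}-(2R)-bornane-10,2-sultam
Product: 21 (2R)-N-{[(2S,3S,4R)-2-[4-(benzyloxy)-3-methoxyphenyl]-4-[4-(benzyloxy)-3-bromo-5-methoxybenzyl]-4-(4,4,5,5-tetramethyl-1,3,2-dioxaborolan-2-yl)oxolan-3-yl]carbonyl}bornane-10,2-sultam, via α-chloro ether 19 (not isolated), via carbonyl ylide 20 (not isolated)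
Conditions: 17 (2.5 equiv), AcCl, CH2Cl2, 0 °C, volatiles removed; then slow addition to 13, CsF (dried, excess), MeCN, 0 °C to rt
Reagents that add atoms: none
Why: AcCl converts acetal 17 into α-chloro ether 19 (acetal–acyl chloride exchange), and fluoride attack at silicon then expels chloride in a 1,3-elimination to give the nonstabilised carbonyl ylide 20, which adds to the electron-poor C=C of 13 in a concerted suprafacial 1,3-dipolar (3+2) cycloaddition; the closest known reaction type is the CsF-induced generation of nonstabilised carbonyl ylides from 1-chloroalkyl (trimethylsilyl)methyl ethers and their addition to acrylates, with the auxiliary-controlled addition of nonstabilised azomethine ylides to N-enoyl bornanesultams as the model for facial control. The oxolane is closed in one (4π+2π) cycloaddition that forms C5–C4 and C2–C3 together. Regiochemistry: the unsubstituted CH2 terminus of 20 (larger HOMO coefficient, because the 4-benzyloxy-3-methoxyphenyl group stabilises positive charge at the benzylic terminus) should bond to the acyl β-carbon C4 (larger LUMO coefficient) and the benzylic terminus to C3, which is also the sterically matched union. C3 and C4: the (Z)-geometry of 13 is transferred stereospecifically so that boron and the acyl group end up trans on the ring, and the sultam (s-cis enoyl, C=O anti to SO2) should screen the C-alpha Si face with a sulfonyl oxygen so that the ylide adds to the C-alpha Re face, which fixes the absolute configuration. C2: the aryl group should take the position remote from the bulky acyl sultam in the transition state (acyl group exo), giving the 2,3-trans ring. The step needs regio-, exo- and facial selectivity and a trap fast enough to outrun ylide collapse; these are to be secured by the polarised ylide, the doubly activated (acyl and boryl) alkene used as limiting component with slow generation of excess 20, and the auxiliary, while pinacol boronates are expected to bind fluoride only reversibly under CsF/MeCN desilylation conditions.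

Step 13
Reactants: 18 2-(benzyloxy)-5-{bis[(trimethylsilyl)methoxy]methyl}-1-bromo-3-methoxybenzene; 14 N-{(Z)-4-[4-(benzyloxy)-3-methoxyphenyl]-3-(4,4,5,5-tetramethyl-1,3,2-dioxaborolan-2-yl)but-2-enoyl}-(2R)-bornane-10,2-sultam
Product: 24 (2R)-N-{[(2S,3S,4R)-2-[4-(benzyloxy)-3-bromo-5-methoxyphenyl]-4-[4-(benzyloxy)-3-methoxybenzyl]-4-(4,4,5,5-tetramethyl-1,3,2-dioxaborolan-2-yl)oxolan-3-yl]carbonyl}bornane-10,2-sultam, via α-chloro ether 22 (not isolated), via carbonyl ylide 23 (not isolated)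
Conditions: 18 (2.5 equiv), AcCl, CH2Cl2, 0 °C, volatiles removed; then slow addition to 14, CsF (dried, excess), MeCN, 0 °C to rt
Reagents that add atoms: none
Why: The same fluoride-induced 1,3-elimination and carbonyl ylide (3+2) cycloaddition as in step 12, with regiochemistry from the polarised ylide, trans C3/C4 from the (Z)-alkene, absolute configuration from C-alpha Re attack on the (2R)-sultam enoyl and 2,3-trans from the exo acyl orientation.

Step 14
Reactants: 21 (2R)-N-{[(2S,3S,4R)-2-[4-(benzyloxy)-3-methoxyphenyl]-4-[4-(benzyloxy)-3-bromo-5-methoxybenzyl]-4-(4,4,5,5-tetramethyl-1,3,2-dioxaborolan-2-yl)oxolan-3-yl]carbonyl}bornane-10,2-sultam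
Product: 26 (3S,4R,5S)-5-[4-(benzyloxy)-3-methoxyphenyl]-3-[4-(benzyloxy)-3-bromo-5-methoxybenzyl]-4-(hydroxymethyl)oxolan-3-ol, via hydroxymethyl boronate 25 (not isolated)
Conditions: LiBH4, MeOH (1 equiv), THF, 0 °C to rt; then 3 M NaOH, 30% H2O2, 0 °C to rt
Reagents that add atoms: hydrogen peroxide OO
Why: Reductive cleavage of the N-acyl sultam by borohydride releases the primary alcohol and the auxiliary, and alkaline peroxide oxidation of the tertiary C–B bond proceeds with retention (1,2-metallate shift), so the C4 hydroxyl takes the place of boron, trans to the hydroxymethyl group.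

Step 15
Reactants: 24 (2R)-N-{[(2S,3S,4R)-2-[4-(benzyloxy)-3-bromo-5-methoxyphenyl]-4-[4-(benzyloxy)-3-methoxybenzyl]-4-(4,4,5,5-tetramethyl-1,3,2-dioxaborolan-2-yl)oxolan-3-yl]carbonyl}bornane-10,2-sultam
Product: 28 (3S,4R,5S)-5-[4-(benzyloxy)-3-bromo-5-methoxyphenyl]-3-[4-(benzyloxy)-3-methoxybenzyl]-4-(hydroxymethyl)oxolan-3-ol, via hydroxymethyl boronate 27 (not isolated)
Conditions: LiBH4, MeOH (1 equiv), THF, 0 °C to rt; then 3 M NaOH, 30% H2O2, 0 °C to rt
Reagents that add atoms: hydrogen peroxide OO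
Why: The same reductive auxiliary cleavage and stereoretentive boronate oxidation as in step 14.

Step 16
Reactants: 28 (3S,4R,5S)-5-[4-(benzyloxy)-3-bromo-5-methoxyphenyl]-3-[4-(benzyloxy)-3-methoxybenzyl]-4-(hydroxymethyl)oxolan-3-ol
Product: 29 (3S,4R,5S)-5-[4-(benzyloxy)-3-methoxy-5-(4,4,5,5-tetramethyl-1,3,2-dioxaborolan-2-yl)phenyl]-3-[4-(benzyloxy)-3-methoxybenzyl]-4-(hydroxymethyl)oxolan-3-ol
Conditions: B2pin2, Pd(dppf)Cl2 (5 mol%), KOAc, 1,4-dioxane, 85 °C
Reagents that add atoms: bis(pinacolato)diboron CC1(C)OB(OC1(C)C)B1OC(C)(C)C(C)(C)O1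
Why: Miyaura borylation of the only aryl bromide; the weak acetate base tolerates the free diol and the benzyl ethers.

Step 17
Reactants: 29 (3S,4R,5S)-5-[4-(benzyloxy)-3-methoxy-5-(4,4,5,5-tetramethyl-1,3,2-dioxaborolan-2-yl)phenyl]-3-[4-(benzyloxy)-3-methoxybenzyl]-4-(hydroxymethyl)oxolan-3-ol; 26 (3S,4R,5S)-5-[4-(benzyloxy)-3-methoxyphenyl]-3-[4-(benzyloxy)-3-bromo-5-methoxybenzyl]-4-(hydroxymethyl)oxolan-3-ol
Product: 30 tetra-O-benzyl ether of the target (ring B C5 joined to ring C C5, all four phenols as benzyl ethers, both oxolanes (3S,4R,5S))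
Conditions: Pd(OAc)2 (5 mol%), SPhos (10 mol%), K3PO4, toluene/H2O, 80 °C
Reagents that add atoms: none
Why: Suzuki–Miyaura cross-coupling with a dialkylbiarylphosphine ligand suited to biaryls bearing one ortho alkoxy group on each ring; no stereocentre is touched and the biaryl axis is not configurationally defined in the target.

Step 18
Reactants: 30 tetra-O-benzyl ether of the target
Product: 31 CNP0269573.1 (5,5'-linked bis-olivil)
Conditions: H2 (1 atm), 10% Pd/C, EtOAc/MeOH, rt
Reagents that add atoms: none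
Why: Hydrogenolysis of the four aryl benzyl ethers under neutral conditions, which are expected to be cleaved much faster than the ring benzylic C2–O1 bonds; acid is avoided because olivil-type oxolanes cyclise to aryltetralins.

## Compound list

1 | 5-bromovanillin | COc1cc(C=O)cc(Br)c1O | starting material
2 | 4-(benzyloxy)-3-bromo-5-methoxybenzaldehyde | COc1cc(C=O)cc(Br)c1OCc1ccccc1 | intermediate
3 | [4-(benzyloxy)-3-bromo-5-methoxyphenyl]methanol | COc1cc(CO)cc(Br)c1OCc1ccccc1 | intermediate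
4 | 2-(benzyloxy)-1-bromo-5-(bromomethyl)-3-methoxybenzene | COc1cc(CBr)cc(Br)c1OCc1ccccc1 | intermediate
5 | [4-(benzyloxy)-3-methoxyphenyl]methanol | COc1cc(CO)ccc1OCc1ccccc1 | starting material
6 | 1-(benzyloxy)-4-(bromomethyl)-2-methoxybenzene | COc1cc(CBr)ccc1OCc1ccccc1 | intermediate
7 | (2R)-bornane-10,2-sultam ((3aS,6R,7aR)-8,8-dimethylhexahydro-3H-3a,6-methano-2,1-benzisothiazole 2,2-dioxide) | CC1(C)[C@@H]2CC[C@]13CS(=O)(=O)N[C@@H]3C2 | starting material
8 | propiolic acid | C#CC(=O)O | starting material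
9 | propiolic pivalic anhydride | C#CC(=O)OC(=O)C(C)(C)C | intermediate
10 | N-propioloyl-(2R)-bornane-10,2-sultam | CC1(C)[C@@H]2CC[C@]13CS(=O)(=O)N(C(=O)C#C)[C@@H]3C2 | intermediate
11 | N-{4-[4-(benzyloxy)-3-bromo-5-methoxyphenyl]but-2-ynoyl}-(2R)-bornane-10,2-sultam | CC1(C)[C@@H]2CC[C@]13CS(=O)(=O)N(C(=O)C#CCc4cc(OC)c(OCc5ccccc5)c(Br)c4)[C@@H]3C2 | intermediate
12 | N-{4-[4-(benzyloxy)-3-methoxyphenyl]but-2-ynoyl}-(2R)-bornane-10,2-sultam | CC1(C)[C@@H]2CC[C@]13CS(=O)(=O)N(C(=O)C#CCc4ccc(OCc5ccccc5)c(OC)c4)[C@@H]3C2 | intermediate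
13 | N-{(Z)-4-[4-(benzyloxy)-3-bromo-5-methoxyphenyl]-3-(4,4,5,5-tetramethyl-1,3,2-dioxaborolan-2-yl)but-2-enoyl}-(2R)-bornane-10,2-sultam | CC1(C)[C@@H]2CC[C@]13CS(=O)(=O)N(C(=O)/C=C(/B4OC(C)(C)C(C)(C)O4)Cc4cc(OC)c(OCc5ccccc5)c(Br)c4)[C@@H]3C2 | intermediate
14 | N-{(Z)-4-[4-(benzyloxy)-3-methoxyphenyl]-3-(4,4,5,5-tetramethyl-1,3,2-dioxaborolan-2-yl)but-2-enoyl}-(2R)-bornane-10,2-sultam | CC1(C)[C@@H]2CC[C@]13CS(=O)(=O)N(C(=O)/C=C(/B4OC(C)(C)C(C)(C)O4)Cc4ccc(OCc5ccccc5)c(OC)c4)[C@@H]3C2 | intermediate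
15 | 4-(benzyloxy)-3-methoxybenzaldehyde | COc1cc(C=O)ccc1OCc1ccccc1 | starting material
16 | (trimethylsilyl)methanol | C[Si](C)(C)CO | starting material
17 | 1-(benzyloxy)-4-{bis[(trimethylsilyl)methoxy]methyl}-2-methoxybenzene | COc1cc(C(OC[Si](C)(C)C)OC[Si](C)(C)C)ccc1OCc1ccccc1 | intermediate
18 | 2-(benzyloxy)-5-{bis[(trimethylsilyl)methoxy]methyl}-1-bromo-3-methoxybenzene | COc1cc(C(OC[Si](C)(C)C)OC[Si](C)(C)C)cc(Br)c1OCc1ccccc1 | intermediate
19 | 1-(benzyloxy)-4-{chloro[(trimethylsilyl)methoxy]methyl}-2-methoxybenzene (racemic) | COc1cc(C(Cl)OC[Si](C)(C)C)ccc1OCc1ccccc1 | intermediate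
20 | carbonyl ylide: [4-(benzyloxy)-3-methoxybenzylidene]oxonium methylide | COc1cc(C=[O+][CH2-])ccc1OCc1ccccc1 | intermediate
21 | (2R)-N-{[(2S,3S,4R)-2-[4-(benzyloxy)-3-methoxyphenyl]-4-[4-(benzyloxy)-3-bromo-5-methoxybenzyl]-4-(4,4,5,5-tetramethyl-1,3,2-dioxaborolan-2-yl)oxolan-3-yl]carbonyl}bornane-10,2-sultam | CC1(C)[C@@H]2CC[C@]13CS(=O)(=O)N(C(=O)[C@@H]4[C@@H](c5ccc(OCc6ccccc6)c(OC)c5)OC[C@@]4(Cc5cc(OC)c(OCc6ccccc6)c(Br)c5)B5OC(C)(C)C(C)(C)O5)[C@@H]3C2 | intermediate
22 | 2-(benzyloxy)-1-bromo-5-{chloro[(trimethylsilyl)methoxy]methyl}-3-methoxybenzene (racemic) | COc1cc(C(Cl)OC[Si](C)(C)C)cc(Br)c1OCc1ccccc1 | intermediate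
23 | carbonyl ylide: [4-(benzyloxy)-3-bromo-5-methoxybenzylidene]oxonium methylide | COc1cc(C=[O+][CH2-])cc(Br)c1OCc1ccccc1 | intermediate
24 | (2R)-N-{[(2S,3S,4R)-2-[4-(benzyloxy)-3-bromo-5-methoxyphenyl]-4-[4-(benzyloxy)-3-methoxybenzyl]-4-(4,4,5,5-tetramethyl-1,3,2-dioxaborolan-2-yl)oxolan-3-yl]carbonyl}bornane-10,2-sultam | CC1(C)[C@@H]2CC[C@]13CS(=O)(=O)N(C(=O)[C@@H]4[C@@H](c5cc(OC)c(OCc6ccccc6)c(Br)c5)OC[C@@]4(Cc5ccc(OCc6ccccc6)c(OC)c5)B5OC(C)(C)C(C)(C)O5)[C@@H]3C2 | intermediate
25 | [(2S,3R,4R)-2-[4-(benzyloxy)-3-methoxyphenyl]-4-[4-(benzyloxy)-3-bromo-5-methoxybenzyl]-4-(4,4,5,5-tetramethyl-1,3,2-dioxaborolan-2-yl)oxolan-3-yl]methanol | COc1cc(C[C@@]2(B3OC(C)(C)C(C)(C)O3)CO[C@H](c3ccc(OCc4ccccc4)c(OC)c3)[C@H]2CO)cc(Br)c1OCc1ccccc1 | intermediate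
26 | (3S,4R,5S)-5-[4-(benzyloxy)-3-methoxyphenyl]-3-[4-(benzyloxy)-3-bromo-5-methoxybenzyl]-4-(hydroxymethyl)oxolan-3-ol | COc1cc(C[C@@]2(O)CO[C@H](c3ccc(OCc4ccccc4)c(OC)c3)[C@H]2CO)cc(Br)c1OCc1ccccc1 | intermediate
27 | [(2S,3R,4R)-2-[4-(benzyloxy)-3-bromo-5-methoxyphenyl]-4-[4-(benzyloxy)-3-methoxybenzyl]-4-(4,4,5,5-tetramethyl-1,3,2-dioxaborolan-2-yl)oxolan-3-yl]methanol | COc1cc(C[C@@]2(B3OC(C)(C)C(C)(C)O3)CO[C@H](c3cc(OC)c(OCc4ccccc4)c(Br)c3)[C@H]2CO)ccc1OCc1ccccc1 | intermediate
28 | (3S,4R,5S)-5-[4-(benzyloxy)-3-bromo-5-methoxyphenyl]-3-[4-(benzyloxy)-3-methoxybenzyl]-4-(hydroxymethyl)oxolan-3-ol | COc1cc(C[C@@]2(O)CO[C@H](c3cc(OC)c(OCc4ccccc4)c(Br)c3)[C@H]2CO)ccc1OCc1ccccc1 | intermediate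
29 | (3S,4R,5S)-5-[4-(benzyloxy)-3-methoxy-5-(4,4,5,5-tetramethyl-1,3,2-dioxaborolan-2-yl)phenyl]-3-[4-(benzyloxy)-3-methoxybenzyl]-4-(hydroxymethyl)oxolan-3-ol | COc1cc(C[C@@]2(O)CO[C@H](c3cc(OC)c(OCc4ccccc4)c(B4OC(C)(C)C(C)(C)O4)c3)[C@H]2CO)ccc1OCc1ccccc1 | intermediate
30 | tetra-O-benzyl ether of the target: (3S,4R,5S)-5-{4-(benzyloxy)-3-[2-(benzyloxy)-5-{[(3S,4R,5S)-5-[4-(benzyloxy)-3-methoxyphenyl]-3-hydroxy-4-(hydroxymethyl)oxolan-3-yl]methyl}-3-methoxyphenyl]-5-methoxyphenyl}-3-[4-(benzyloxy)-3-methoxybenzyl]-4-(hydroxymethyl)oxolan-3-ol | COc1cc(C[C@@]2(O)CO[C@H](c3cc(OC)c(OCc4ccccc4)c(-c4cc(C[C@@]5(O)CO[C@H](c6ccc(OCc7ccccc7)c(OC)c6)[C@H]5CO)cc(OC)c4OCc4ccccc4)c3)[C@H]2CO)ccc1OCc1ccccc1 | intermediate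
31 | CNP0269573.1: (3S,4R,5S)-5-{4-hydroxy-3-[2-hydroxy-5-{[(3S,4R,5S)-3-hydroxy-5-(4-hydroxy-3-methoxyphenyl)-4-(hydroxymethyl)oxolan-3-yl]methyl}-3-methoxyphenyl]-5-methoxyphenyl}-3-(4-hydroxy-3-methoxybenzyl)-4-(hydroxymethyl)oxolan-3-ol | COc1cc(C[C@@]2(O)CO[C@H](c3cc(OC)c(O)c(-c4cc(C[C@@]5(O)CO[C@H](c6ccc(O)c(OC)c6)[C@H]5CO)cc(OC)c4O)c3)[C@H]2CO)ccc1O | target

## Step count and risks

Total step count: 18. Longest linear sequence: 9 steps (steps 1, 2, 3, 6, 8, 12, 14, 17, 18).

Steps most likely to fail: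

1. Step 12. What may go wrong: trapping of the short-lived ylide by a trisubstituted, β,β-disubstituted alkene may be slower than ylide collapse (electrocyclisation to the aryloxirane, dimerisation); fluoride may tie up the boronate or deconjugate the enoyl unit through its benzylic γ-hydrogens; and facial or exo selectivity may be low. The fallback moves the C4 oxygen out of the cycloaddition and uses a less hindered acceptor; it sets out from 11 and 17 and comes back at 26. Compound 11 would be isomerised with Et3N (cat.) in CH2Cl2 to the allenoyl sultam N-{4-[4-(benzyloxy)-3-bromo-5-methoxyphenyl]buta-2,3-dienoyl}-(2R)-bornane-10,2-sultam F1 (allene axis not controlled). Ylide 20, generated from 17 through 19 as in step 12, should add across the α,β-double bond of F1 (CH2 terminus to the central allene carbon, same auxiliary control of the C-alpha face, aryl trans to the acyl group) to give the benzylidene oxolane (2R)-N-{[(2S,3S)-2-[4-(benzyloxy)-3-methoxyphenyl]-4-[4-(benzyloxy)-3-bromo-5-methoxybenzylidene]oxolan-3-yl]carbonyl}bornane-10,2-sultam F2 (alkene geometry immaterial). Epoxidation of the exocyclic styrene-type double bond with dimethyldioxirane (acetone, −20 °C) on the face anti to the adjacent acyl sultam should give the C4 spiro-epoxide of F2 with the epoxide oxygen trans to the acyl group F3 (benzylic epoxide carbon not controlled). LiEt3BH (THF, 0 °C) would then cleave the auxiliary reductively and open the epoxide at its benzylic CH carbon, leaving the tertiary C4 alcohol, which is compound 26.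

2. Step 13. What may go wrong: the same competition between ylide collapse and cycloaddition, the same fluoride sensitivity of the boryl enoyl unit and the same selectivity questions as in step 12, here with the bromine-bearing ylide 23. The fallback sets out from 12 and 18 and comes back at 28. Compound 12 would be isomerised (Et3N cat., CH2Cl2) to N-{4-[4-(benzyloxy)-3-methoxyphenyl]buta-2,3-dienoyl}-(2R)-bornane-10,2-sultam F4. Ylide 23, generated from 18 through 22 as in step 13, should add across its α,β-double bond to give (2R)-N-{[(2S,3S)-2-[4-(benzyloxy)-3-bromo-5-methoxyphenyl]-4-[4-(benzyloxy)-3-methoxybenzylidene]oxolan-3-yl]carbonyl}bornane-10,2-sultam F5. Dimethyldioxirane should give the C4 spiro-epoxide of F5 with the epoxide oxygen trans to the acyl group F6, and LiEt3BH (THF, 0 °C) would cleave the auxiliary and open the epoxide at the benzylic carbon to give compound 28.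

3. Step 6. What may go wrong: under the carbonate conditions the skipped ynoyl imide may undergo prototropic shift to the allenoyl isomer, or the activated N-propioloyl sultam may be degraded before coupling. The fallback attaches the auxiliary last; it sets out from 4 and comes back at 13. Compound 4 would be coupled with tert-butyl propiolate (CuI, K2CO3, n-Bu4NI, MeCN), the ester case of this coupling, to give tert-butyl 4-[4-(benzyloxy)-3-bromo-5-methoxyphenyl]but-2-ynoate F7. Copper-catalysed borylcupration–protonation (B2pin2, CuCl, Xantphos, NaOt-Bu, MeOH, THF) should give tert-butyl (Z)-4-[4-(benzyloxy)-3-bromo-5-methoxyphenyl]-3-(4,4,5,5-tetramethyl-1,3,2-dioxaborolan-2-yl)but-2-enoate F8. TFA in CH2Cl2 at 0 °C would remove the tert-butyl group to give (Z)-4-[4-(benzyloxy)-3-bromo-5-methoxyphenyl]-3-(4,4,5,5-tetramethyl-1,3,2-dioxaborolan-2-yl)but-2-enoic acid F9. Activation with t-BuCOCl/Et3N to the mixed pivalic anhydride of F9 F10 and reaction with lithiated 7 (THF, −78 °C) would give compound 13.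

## Further compounds

F1 | step 12 | N-{4-[4-(benzyloxy)-3-bromo-5-methoxyphenyl]buta-2,3-dienoyl}-(2R)-bornane-10,2-sultam | CC1(C)[C@@H]2CC[C@]13CS(=O)(=O)N(C(=O)C=C=Cc4cc(OC)c(OCc5ccccc5)c(Br)c4)[C@@H]3C2
F2 | step 12 | (2R)-N-{[(2S,3S)-2-[4-(benzyloxy)-3-methoxyphenyl]-4-[4-(benzyloxy)-3-bromo-5-methoxybenzylidene]oxolan-3-yl]carbonyl}bornane-10,2-sultam | CC1(C)[C@@H]2CC[C@]13CS(=O)(=O)N(C(=O)[C@@H]4[C@@H](c5ccc(OCc6ccccc6)c(OC)c5)OCC4=Cc4cc(OC)c(OCc5ccccc5)c(Br)c4)[C@@H]3C2
F3 | step 12 | C4 spiro-epoxide of F2 (epoxide oxygen on C4 trans to the acyl group) | CC1(C)[C@@H]2CC[C@]13CS(=O)(=O)N(C(=O)[C@@H]4[C@@H](c5ccc(OCc6ccccc6)c(OC)c5)OC[C@@]45OC5c4cc(OC)c(OCc5ccccc5)c(Br)c4)[C@@H]3C2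
F4 | step 13 | N-{4-[4-(benzyloxy)-3-methoxyphenyl]buta-2,3-dienoyl}-(2R)-bornane-10,2-sultam | CC1(C)[C@@H]2CC[C@]13CS(=O)(=O)N(C(=O)C=C=Cc4ccc(OCc5ccccc5)c(OC)c4)[C@@H]3C2
F5 | step 13 | (2R)-N-{[(2S,3S)-2-[4-(benzyloxy)-3-bromo-5-methoxyphenyl]-4-[4-(benzyloxy)-3-methoxybenzylidene]oxolan-3-yl]carbonyl}bornane-10,2-sultam | CC1(C)[C@@H]2CC[C@]13CS(=O)(=O)N(C(=O)[C@@H]4[C@@H](c5cc(OC)c(OCc6ccccc6)c(Br)c5)OCC4=Cc4ccc(OCc5ccccc5)c(OC)c4)[C@@H]3C2
F6 | step 13 | C4 spiro-epoxide of F5 (epoxide oxygen on C4 trans to the acyl group) | CC1(C)[C@@H]2CC[C@]13CS(=O)(=O)N(C(=O)[C@@H]4[C@@H](c5cc(OC)c(OCc6ccccc6)c(Br)c5)OC[C@@]45OC5c4ccc(OCc5ccccc5)c(OC)c4)[C@@H]3C2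
F7 | step 6 | tert-butyl 4-[4-(benzyloxy)-3-bromo-5-methoxyphenyl]but-2-ynoate | COc1cc(CC#CC(=O)OC(C)(C)C)cc(Br)c1OCc1ccccc1
F8 | step 6 | tert-butyl (Z)-4-[4-(benzyloxy)-3-bromo-5-methoxyphenyl]-3-(4,4,5,5-tetramethyl-1,3,2-dioxaborolan-2-yl)but-2-enoate | COc1cc(C/C(B2OC(C)(C)C(C)(C)O2)=C\C(=O)OC(C)(C)C)cc(Br)c1OCc1ccccc1
F9 | step 6 | (Z)-4-[4-(benzyloxy)-3-bromo-5-methoxyphenyl]-3-(4,4,5,5-tetramethyl-1,3,2-dioxaborolan-2-yl)but-2-enoic acid | COc1cc(C/C(B2OC(C)(C)C(C)(C)O2)=C\C(=O)O)cc(Br)c1OCc1ccccc1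
F10 | step 6 | mixed pivalic anhydride of F9 | COc1cc(C/C(B2OC(C)(C)C(C)(C)O2)=C\C(=O)OC(=O)C(C)(C)C)cc(Br)c1OCc1ccccc1
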